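A direct plan would take both rings from one benzylic alcohol, (3-bromo-4,5-dimethoxyphenyl)methanol A1. Acetylation would give A2, ring bromination plus HBr would give the benzylic bromide A3, an AgOSO2CF3-promoted Friedel–Crafts benzylation of A2 by A3 would give the diarylmethane A4, and BBr3 would unmask the target.
Its weakest steps would be:
- the Friedel–Crafts union of A2 and A3: the bond must form at the most crowded position of A2 (between CH2OAc and Br), regiocontrol rests only on the different conformations of two methoxy groups, and an excess of A2 would be needed to hold back double benzylation;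
- the closing BBr3 treatment of A4: four ether cleavages and an acetate-to-bromide exchange at once, then hydrolysis through a para-quinone methide beside two free catechols, so the sensitive benzylic position is put at risk in the last step;
- the shuffle at the benzylic oxygen (alcohol A1, acetate A2, later bromide, later alcohol again): three changes of one group that build nothing.

**Retrosynthetic overview**
Ring A (C1 CH2OH, C2 CH2–ring B, C3 Br, C4/C5 OH, C6 H) is not bought but built by a [2+2+2] alkyne cyclotrimerisation: C6, C1, C2 and C3 come from an ether-tethered bromodiyne, C4 and C5 from bis(boryl)acetylene.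
The same step closes the five-membered oxygen ring of a 1-arylphthalan, whose O-bridge is the latent ortho pair C1–CH2OH / C2–CH2–ring B; ionic hydrogenation of its doubly benzylic C–O bond later releases both groups.
Ring B comes intact from 5-bromovanillin; the bromine of ring A sits on an alkyne carbon and its two hydroxyls arrive as C–B bonds, so no substituent of ring A is placed by electrophilic substitution.
Ring order: ring B (given), then the O-ring and ring A together (step 7), then the O-ring is opened (step 8).
There is no Friedel–Crafts union and no BBr3; the benzylic alcohol is set free while ring A is still deactivated by boron, and the phenols appear last by mild C–B oxidation.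

Key step: step 7

Remark: intermediates 5, 6, 7 and 9 carry one stereocentre and are used as racemates, since this centre becomes the achiral CH2 bridge in step 8; alkyne 8 is taken as a purchased reagent.

Step 1
Reactants: 1 5-bromovanillin (3-bromo-4-hydroxy-5-methoxybenzaldehyde)
Product: 2 2,3-dibromo-4-hydroxy-5-methoxybenzaldehyde
Conditions: Br2 (1.2 equiv), Fe powder (cat.), AcOH, rt to 50 °C
Reagents that add atoms: bromine, BrBr
Why: Iron-catalysed electrophilic aromatic bromination should go para to the methoxy group, because the positions ortho and para to the free hydroxyl are already occupied, which gives the 2,3-dibromo pattern of ring B.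

Step 2
Reactants: 2 2,3-dibromo-4-hydroxy-5-methoxybenzaldehyde
Product: 3 2,3-dibromo-4,5-dihydroxybenzaldehyde
Conditions: AlCl3 (1.5 equiv), pyridine (4.5 equiv), CH2Cl2, reflux; then 2 M HCl
Reagents that add atoms: none
Why: Chelation-assisted O-demethylation, in which the aluminium phenoxide of the 4-hydroxyl binds the neighbouring methoxy oxygen and pyridine removes the methyl group by SN2, should spare the aldehyde and both aryl bromides.

Step 3
Reactants: 3 2,3-dibromo-4,5-dihydroxybenzaldehyde
Product: 4 2,3-dibromo-4,5-bis(methoxymethoxy)benzaldehyde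
Conditions: NaH (2.4 equiv), MOMCl (2.6 equiv), DMF, 0 °C to rt
Reagents that add atoms: chloromethyl methyl ether, COCCl
Why: Williamson-type O-alkylation of the catechol dianion gives two acetal ethers that should withstand the Grignard, silver, hydride-base and ruthenium steps and fall off in the acid of step 8.

Step 4
Reactants: 4 2,3-dibromo-4,5-bis(methoxymethoxy)benzaldehyde
Product: 5 1-[2,3-dibromo-4,5-bis(methoxymethoxy)phenyl]prop-2-yn-1-ol (racemic)
Conditions: HC≡CMgBr (1.5 equiv, 0.5 M in THF), THF, −20 to 0 °C; then sat. aq NH4Cl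
Reagents that add atoms: ethynylmagnesium bromide, C#C[Mg]Br
Why: Grignard 1,2-addition to the aldehyde builds the propargylic carbinol without exchange at the aryl bromides at this temperature, and the new stereocentre is formed as a racemate because it is erased in step 8.

Step 5
Reactants: 5 1-[2,3-dibromo-4,5-bis(methoxymethoxy)phenyl]prop-2-yn-1-ol (racemic)
Product: 6 3-bromo-1-[2,3-dibromo-4,5-bis(methoxymethoxy)phenyl]prop-2-yn-1-ol (racemic)
Conditions: NBS (1.1 equiv), AgNO3 (10 mol%), acetone, rt, dark
Reagents that add atoms: N-bromosuccinimide, O=C1CCC(=O)N1Br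
Why: Silver-catalysed electrophilic bromination of the terminal alkyne (through the silver acetylide) places the future C3 bromine of ring A on carbon at the alkyne stage, where its position is unambiguous, while the doubly brominated arene should not react with NBS under these neutral conditions.

Step 6
Reactants: 6 3-bromo-1-[2,3-dibromo-4,5-bis(methoxymethoxy)phenyl]prop-2-yn-1-ol (racemic)
Product: 7 2,3-dibromo-1-[3-bromo-1-(prop-2-yn-1-yloxy)prop-2-yn-1-yl]-4,5-bis(methoxymethoxy)benzene (racemic)
Conditions: NaH (1.2 equiv), propargyl bromide (1.5 equiv), n-Bu4NI (cat.), THF/DMF (4:1), 0 °C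
Reagents that add atoms: propargyl bromide (3-bromoprop-1-yne), C#CCBr
Why: Williamson etherification of the sodium alkoxide with the reactive propargylic bromide completes the 1,6-diyne whose oxygen tether will become the CH2OH group; the 1-bromoalkyne should tolerate alkoxide at 0 °C and the stereocentre is untouched.

Step 7
Reactants: 7 2,3-dibromo-1-[3-bromo-1-(prop-2-yn-1-yloxy)prop-2-yn-1-yl]-4,5-bis(methoxymethoxy)benzene (racemic); 8 2,2'-(ethyne-1,2-diyl)bis(4,4,5,5-tetramethyl-1,3,2-dioxaborolane)
Product: 9 7-bromo-1-[2,3-dibromo-4,5-bis(methoxymethoxy)phenyl]-5,6-bis(4,4,5,5-tetramethyl-1,3,2-dioxaborolan-2-yl)-1,3-dihydro-2-benzofuran (racemic 1-arylphthalan)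
Conditions: Cp*RuCl(cod) (10 mol%), 8 (3 equiv, excess recovered), ClCH2CH2Cl, 60 °C, 7 added over 6 h, under Ar
Reagents that add atoms: none
Why: This is a metal-catalysed [2+2+2] alkyne cyclotrimerisation in which the Cp*RuCl fragment couples the two tethered alkynes of 7 oxidatively to a ruthenacyclopentadiene, alkyne 8 inserts and reductive elimination releases the arene, so that three C–C bonds (C3a–C7a, C4–C5 and C6–C7 of the phthalan) form in one operation. The closest known reaction type is the Cp*RuCl(cod)-catalysed cycloaddition of ether-tethered 1,6-diynes, 1-haloalkyne termini included, with alkynylboronates to give borylated phthalans. The five-membered oxygen ring closes in the oxidative cyclisation that joins the two inner alkyne carbons, and ring A closes when the two carbons of 8 bridge the two diyne termini. No new stereocentre is formed: the carbinol centre of 7 is carried unchanged as racemic C1 of the phthalan and is erased in step 8. Regiochemistry needs no control, because 8 is symmetrical and the tether fixes Br at C7 next to the aryl-bearing carbon and H at C4; cross-coupling over diyne dimerisation should be secured by slow addition of 7 to an excess of 8, which is too hindered to trimerise by itself. The alkynyl C–Br bond must survive, and 1-haloalkynes are established substrates of Cp*RuCl(cod).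

Step 8
Reactants: 9 7-bromo-1-[2,3-dibromo-4,5-bis(methoxymethoxy)phenyl]-5,6-bis(4,4,5,5-tetramethyl-1,3,2-dioxaborolan-2-yl)-1,3-dihydro-2-benzofuran (racemic)
Product: 11 3-bromo-4-(2,3-dibromo-4,5-dihydroxybenzyl)-5-(hydroxymethyl)benzene-1,2-diol, via ring-opened bis(boronate) catechol 10 (not isolated)
Conditions: Et3SiH (5 equiv), CF3CO2H/CH2Cl2 (1:4), 0 °C to rt; evaporate; then NaBO3·4H2O (8 equiv), THF/H2O (1:1), rt, under Ar; work-up at pH 4
Reagents that add atoms: sodium perborate, [Na+].[Na+].O[B-]1(O)OO[B-](O)(O)OO1
Why: In this ionic hydrogenation followed by ipso-hydroxylation, acid removes both methoxymethyl acetals, the freed 4-hydroxyl of ring B (para to the diarylmethyl carbon) drives ionisation of the doubly benzylic C1–O bond and Et3SiH reduces the cation to the CH2 bridge while ring A, still carrying two boryl groups, is too electron-poor for its primary benzylic C–O bond to ionise, and perborate then turns both C–B bonds into C–OH by 1,2-aryl migration from boron to oxygen with the borate formed shielding the catechols, so that the stereocentre disappears and the achiral target results.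

**Compound list**
1 | 5-bromovanillin (3-bromo-4-hydroxy-5-methoxybenzaldehyde) | COc1cc(C=O)cc(Br)c1O | starting material
2 | 2,3-dibromo-4-hydroxy-5-methoxybenzaldehyde | COc1cc(C=O)c(Br)c(Br)c1O | intermediate
3 | 2,3-dibromo-4,5-dihydroxybenzaldehyde | O=Cc1cc(O)c(O)c(Br)c1Br | intermediate
4 | 2,3-dibromo-4,5-bis(methoxymethoxy)benzaldehyde | COCOc1cc(C=O)c(Br)c(Br)c1OCOC | intermediate
5 | 1-[2,3-dibromo-4,5-bis(methoxymethoxy)phenyl]prop-2-yn-1-ol (racemic) | C#CC(O)c1cc(OCOC)c(OCOC)c(Br)c1Br | intermediate
6 | 3-bromo-1-[2,3-dibromo-4,5-bis(methoxymethoxy)phenyl]prop-2-yn-1-ol (racemic) | BrC#CC(O)c1cc(OCOC)c(OCOC)c(Br)c1Br | intermediate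
7 | 2,3-dibromo-1-[3-bromo-1-(prop-2-yn-1-yloxy)prop-2-yn-1-yl]-4,5-bis(methoxymethoxy)benzene (racemic) | C#CCOC(C#CBr)c1cc(OCOC)c(OCOC)c(Br)c1Br | intermediate
8 | 2,2'-(ethyne-1,2-diyl)bis(4,4,5,5-tetramethyl-1,3,2-dioxaborolane) | CC1(C)OB(OC1(C)C)C#CB1OC(C)(C)C(C)(C)O1 | starting material
9 | 7-bromo-1-[2,3-dibromo-4,5-bis(methoxymethoxy)phenyl]-5,6-bis(4,4,5,5-tetramethyl-1,3,2-dioxaborolan-2-yl)-1,3-dihydro-2-benzofuran (racemic) | CC1(C)OB(OC1(C)C)c1cc2COC(c3cc(OCOC)c(OCOC)c(Br)c3Br)c2c(Br)c1B1OC(C)(C)C(C)(C)O1 | intermediate
10 | 3,4-dibromo-5-{[2-bromo-6-(hydroxymethyl)-3,4-bis(4,4,5,5-tetramethyl-1,3,2-dioxaborolan-2-yl)phenyl]methyl}benzene-1,2-diol | OCc1cc(B2OC(C)(C)C(C)(C)O2)c(B2OC(C)(C)C(C)(C)O2)c(Br)c1Cc1cc(O)c(O)c(Br)c1Br | intermediate (not isolated)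
11 | 3-bromo-4-(2,3-dibromo-4,5-dihydroxybenzyl)-5-(hydroxymethyl)benzene-1,2-diol (achiral) | OCc1cc(O)c(O)c(Br)c1Cc1cc(O)c(O)c(Br)c1Br | target

**Step count**
Total steps: 8. Longest linear sequence: 8 steps (1 to 11); alkyne 8 enters at step 7 as a purchased reagent.

**Steps most likely to fail**

1. Step 7. Insertion of the hindered, electron-poor diboryl alkyne into the ruthenacycle may be slow, so that the diyne dimerises or oligomerises, or the metal may insert into the alkynyl C–Br bond. The fallback moves the bromine behind the cycloaddition; it sets out from 4 and comes back at 9. Addition of LiC≡CSiMe3 (THF, −78 °C) to 4 should give 1-[2,3-dibromo-4,5-bis(methoxymethoxy)phenyl]-3-(trimethylsilyl)prop-2-yn-1-ol F1. O-Propargylation (NaH, propargyl bromide, THF/DMF, 0 °C) should give the silyl-terminated diyne {3-[2,3-dibromo-4,5-bis(methoxymethoxy)phenyl]-3-(prop-2-yn-1-yloxy)prop-1-yn-1-yl}trimethylsilane F2. Cobalt-mediated co-cyclisation with 8 (CpCo(CO)2, hν, xylene, reflux), a setting made for silyl-capped diynes and bulky alkynes, should give the 7-(trimethylsilyl)phthalan bis(boronate) F3. Ipso-bromodesilylation (Br2, pyridine, CH2Cl2, 0 °C) should then replace silicon by bromine and return to 9.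

2. Step 8. Capture of the crowded diarylmethyl cation by ring B of a second molecule may compete with hydride transfer, and the free ring B catechol may be degraded during the C–B oxidation. The fallback inverts the order so that a different ring drives the ionisation; it sets out from 9 and comes back at 11. Oxidation of 9 with NaBO3·4H2O (THF/H2O, rt), while ring B is still protected, should give 7-bromo-1-[2,3-dibromo-4,5-bis(methoxymethoxy)phenyl]-1,3-dihydro-2-benzofuran-5,6-diol F4. Its 5-hydroxyl is para to the diarylmethyl carbon, so the C1–O bond should open under much milder acid. Et3SiH (3.5 equiv) in 10% CF3CO2H/CH2Cl2 at −20 to 0 °C should then reduce and deprotect to 11, the small excess of silane and the low temperature guarding the primary benzylic alcohol.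

3. Step 6. The 1-bromoalkyne may decompose under the alkoxide base (addition to the triple bond, halogen transfer), or the product may isomerise from propargyl to allene. The fallback keeps the bromoalkyne away from strong base; it sets out from 5 and comes back at 7. Alkylation of 5 with 3-bromo-1-(triisopropylsilyl)prop-1-yne (NaH, THF, 0 °C) should give 2,3-dibromo-4,5-bis(methoxymethoxy)-1-(1-{[3-(triisopropylsilyl)prop-2-yn-1-yl]oxy}prop-2-yn-1-yl)benzene F5. Bromination of its only terminal alkyne (NBS, AgNO3 cat., acetone; the triisopropylsilyl alkyne is inert) should give 2,3-dibromo-1-(3-bromo-1-{[3-(triisopropylsilyl)prop-2-yn-1-yl]oxy}prop-2-yn-1-yl)-4,5-bis(methoxymethoxy)benzene F6. Removal of the silyl cap with n-Bu4NF/AcOH (THF, 0 °C) should give 7.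

**Further compounds**
F1 | step 7 | 1-[2,3-dibromo-4,5-bis(methoxymethoxy)phenyl]-3-(trimethylsilyl)prop-2-yn-1-ol (racemic) | C[Si](C)(C)C#CC(O)c1cc(OCOC)c(OCOC)c(Br)c1Br
F2 | step 7 | {3-[2,3-dibromo-4,5-bis(methoxymethoxy)phenyl]-3-(prop-2-yn-1-yloxy)prop-1-yn-1-yl}trimethylsilane (racemic) | C#CCOC(C#C[Si](C)(C)C)c1cc(OCOC)c(OCOC)c(Br)c1Br
F3 | step 7 | 1-[2,3-dibromo-4,5-bis(methoxymethoxy)phenyl]-5,6-bis(4,4,5,5-tetramethyl-1,3,2-dioxaborolan-2-yl)-7-(trimethylsilyl)-1,3-dihydro-2-benzofuran (racemic) | CC1(C)OB(OC1(C)C)c1cc2COC(c3cc(OCOC)c(OCOC)c(Br)c3Br)c2c([Si](C)(C)C)c1B1OC(C)(C)C(C)(C)O1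
F4 | step 8 | 7-bromo-1-[2,3-dibromo-4,5-bis(methoxymethoxy)phenyl]-1,3-dihydro-2-benzofuran-5,6-diol (racemic) | Oc1cc2COC(c3cc(OCOC)c(OCOC)c(Br)c3Br)c2c(Br)c1O
F5 | step 6 | 2,3-dibromo-4,5-bis(methoxymethoxy)-1-(1-{[3-(triisopropylsilyl)prop-2-yn-1-yl]oxy}prop-2-yn-1-yl)benzene (racemic) | C#CC(OCC#C[Si](C(C)C)(C(C)C)C(C)C)c1cc(OCOC)c(OCOC)c(Br)c1Br
F6 | step 6 | 2,3-dibromo-1-(3-bromo-1-{[3-(triisopropylsilyl)prop-2-yn-1-yl]oxy}prop-2-yn-1-yl)-4,5-bis(methoxymethoxy)benzene (racemic) | BrC#CC(OCC#C[Si](C(C)C)(C(C)C)C(C)C)c1cc(OCOC)c(OCOC)c(Br)c1Br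
A1 | direct plan | (3-bromo-4,5-dimethoxyphenyl)methanol | COc1cc(CO)cc(Br)c1OC
A2 | direct plan | 3-bromo-4,5-dimethoxybenzyl acetate | CC(=O)OCc1cc(OC)c(OC)c(Br)c1
A3 | direct plan | 2,3-dibromo-1-(bromomethyl)-4,5-dimethoxybenzene | BrCc1cc(OC)c(OC)c(Br)c1Br
A4 | direct plan | 3-bromo-2-(2,3-dibromo-4,5-dimethoxybenzyl)-4,5-dimethoxybenzyl acetate | CC(=O)OCc1cc(OC)c(OC)c(Br)c1Cc1cc(OC)c(OC)c(Br)c1Br
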